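**Strategy.** The route rests on reading the furanone ring (O1, C2 carbonyl, C3, C4, C5; exocyclic C6) together with the side-chain carbinol C1' as a β-bromo Morita–Baylis–Hillman motif: C1'–O sits on C3, which carries the C2 carbonyl and is doubly bonded to the brominated C4. One three-component bromo-aldol therefore forges C4–Br and C3–C1' at once and fixes C1' as R under catalyst control. Its substrate is an acyclic ynoate whose alkyne carbons become C3 and C4 and whose silylated tribromomethyl carbinol already supplies C5, O1 and C6. Lactonisation, loss of HBr and acetylation then finish the target.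

Key step: step 3

Remark: the carbon that becomes C5 is racemic from step 1, so compounds 10–13 are pairs of epimers at that carbon (each R at C1'); they merge when it becomes sp2 in step 5.

Assumption: the (S)-prolinol-derived oxazaborolidinium ion is taken to leave the Si face of bound butanal open; should the sense prove opposite, the (R)-catalyst would be used in the same way.

**Step 1**
Reactants: 1 methyl propiolate; 2 tribromoacetaldehyde (bromal)
Product: 5 methyl 5,5,5-tribromo-4-hydroxypent-2-ynoate (racemic), via lithium acetylide 3 (not isolated), via lithium alkoxide 4 (not isolated)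
Conditions: LiHMDS, THF, −78 °C; then 2, −78 °C; AcOH/THF quench at −78 °C
Reagents that add atoms: none
Why: 1,2-addition of a lithium acetylide to a non-enolisable, very electrophilic aldehyde is fast at −78 °C, and the cold acetic-acid quench protonates the tribromomethyl alkoxide before it can revert or cyclise, the new carbinol centre being left racemic on purpose because step 5 removes it.

**Step 2**
Reactants: 5 methyl 5,5,5-tribromo-4-hydroxypent-2-ynoate
Product: 6 methyl 5,5,5-tribromo-4-(triethylsilyloxy)pent-2-ynoate (racemic)
Conditions: TESOTf, 2,6-lutidine, CH2Cl2, −78 → 0 °C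
Reagents that add atoms: triethylsilyl trifluoromethanesulfonate, CC[Si](CC)(CC)OS(=O)(=O)C(F)(F)F
Why: Silyl triflate O-silylation with a hindered, non-nucleophilic pyridine base caps the acidic, crowded carbinol without offering a nucleophile to the ynoate or a base able to attack the tribromomethyl carbinol, and the triethylsilyl ether is chosen because it should survive a halosilane and a Lewis acid at −78 °C yet fall to HF without base.

**Step 3**
Reactants: 6 methyl 5,5,5-tribromo-4-(triethylsilyloxy)pent-2-ynoate; 7 butanal; 8 bromotrimethylsilane
Product: 11 methyl (2E)-3,5,5,5-tetrabromo-2-[(1R)-1-hydroxybutyl]-4-(triethylsilyloxy)pent-2-enoate (two epimers at C4), via silyl allenolate 9 (not isolated), via aldol trimethylsilyl ether 10 (not isolated)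
Conditions: (S)-o-tolyl-CBS oxazaborolidine·Tf2NH (20 mol %), CH2Cl2, −78 → −40 °C; then 1 M HCl, THF, 0 °C
Reagents that add atoms: bromotrimethylsilane (8), C[Si](C)(C)Br
Why: With silicon engaging the ester carbonyl oxygen, ynoate 6 takes up bromide from 8 at the alkyne carbon remote from the ester (future C4) to give the β-bromo silyl allenolate 9, whose central carbon (future C3) adds in Mukaiyama fashion to butanal bound to the cationic oxazaborolidinium, and silyl transfer to the aldolate gives 10, from which dilute acid removes only the trimethylsilyl group. The closest known reaction is the three-component halo-aldol (β-halo Morita–Baylis–Hillman) coupling of alkynoates, halotrimethylsilanes and aldehydes under chiral oxazaborolidinium catalysis, run here on a γ-silyloxy internal ynoate with the bromosilane. No ring is closed. The single new stereocentre C1' is controlled by the catalyst, which blocks one face of the coordinated aldehyde so that the allenolate adds to the Si face and C1' becomes R, while the remote racemic silyloxy carbon only doubles the product into two epimers that converge later. The step needs β-regioselective bromide delivery, secured by the ynoate polarisation reinforced by the inductively withdrawing tribromomethyl carbinol, and E geometry, secured because the aldehyde approaches the allenolate in the plane of the C4 substituents past the small bromine and away from the branched silyloxy(tribromomethyl)methyl group, leaving the ester cis to the future C5. The tribromomethyl group and the triethylsilyl ether meet neither base, metal nor fluoride at this temperature.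

**Step 4**
Reactants: 11 methyl (2E)-3,5,5,5-tetrabromo-2-[(1R)-1-hydroxybutyl]-4-(triethylsilyloxy)pent-2-enoate
Product: 13 4-bromo-3-[(1R)-1-hydroxybutyl]-5-(tribromomethyl)furan-2(5H)-one (two epimers at C5), via dihydroxy ester 12 (not isolated)
Conditions: 48% aq. HF, MeCN, 0 °C → rt; then TsOH·H2O (cat.), PhMe, 50 °C
Reagents that add atoms: none
Why: HF desilylation frees the hydroxyl that the tetrasubstituted alkene holds cis to the methyl ester, and acid-catalysed transesterification (5-exo-trig lactonisation) should close the butenolide with loss of methanol, while the C1' hydroxyl could only form a four-membered ring and C1' itself is not touched.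

**Step 5**
Reactants: 13 4-bromo-3-[(1R)-1-hydroxybutyl]-5-(tribromomethyl)furan-2(5H)-one
Product: 14 4-bromo-5-(dibromomethylidene)-3-[(1R)-1-hydroxybutyl]furan-2(5H)-one
Conditions: Et3N (1.2 equiv), CH2Cl2, 0 °C
Reagents that add atoms: none
Why: The C5 hydrogen is the γ-hydrogen of a butenolide and is further acidified by the tribromomethyl group, so the amine should remove it to a 2-oxidofuran that expels bromide from C6 (E1cB dehydrobromination), which erases the C5 centre, and with C1' still a free hydroxyl there is no second leaving group on the side chain and no path to epimerise C1'.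

**Step 6**
Reactants: 14 4-bromo-5-(dibromomethylidene)-3-[(1R)-1-hydroxybutyl]furan-2(5H)-one
Product: 15 (1R)-1-[4-bromo-5-(dibromomethylidene)-2-oxo-2,5-dihydrofuran-3-yl]butyl acetate (target)
Conditions: Ac2O, Sc(OTf)3 (1 mol %), MeCN, 0 °C
Reagents that add atoms: acetic anhydride, CC(=O)OC(C)=O
Why: Lewis-acid-catalysed acetylation of a secondary alcohol with acetic anhydride runs without base or nucleophilic catalyst, conditions under which the amine-sensitive brominated dienone should be inert, and since the C1'–O bond is not broken the R configuration is retained.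

**Compound list**
1 | methyl propiolate (methyl prop-2-ynoate) | C#CC(=O)OC | starting material
2 | tribromoacetaldehyde (bromal) | O=CC(Br)(Br)Br | starting material
3 | methyl 3-lithioprop-2-ynoate | [Li]C#CC(=O)OC | intermediate
4 | lithium alkoxide of methyl 5,5,5-tribromo-4-hydroxypent-2-ynoate (racemic) | COC(=O)C#CC(O[Li])C(Br)(Br)Br | intermediate
5 | methyl 5,5,5-tribromo-4-hydroxypent-2-ynoate (racemic) | COC(=O)C#CC(O)C(Br)(Br)Br | intermediate
6 | methyl 5,5,5-tribromo-4-(triethylsilyloxy)pent-2-ynoate (racemic) | COC(=O)C#CC(O[Si](CC)(CC)CC)C(Br)(Br)Br | intermediate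
7 | butanal | CCCC=O | starting material
8 | bromotrimethylsilane | C[Si](C)(C)Br | starting material
9 | 3,5,5,5-tetrabromo-1-methoxy-4-(triethylsilyloxy)-1-(trimethylsilyloxy)penta-1,2-diene (β-bromo silyl allenolate, stereochemistry undefined) | COC(O[Si](C)(C)C)=C=C(Br)C(O[Si](CC)(CC)CC)C(Br)(Br)Br | intermediate
10 | methyl (2E)-3,5,5,5-tetrabromo-4-(triethylsilyloxy)-2-[(1R)-1-(trimethylsilyloxy)butyl]pent-2-enoate (two epimers at C4) | CCC[C@@H](O[Si](C)(C)C)/C(C(=O)OC)=C(\Br)C(O[Si](CC)(CC)CC)C(Br)(Br)Br | intermediate
11 | methyl (2E)-3,5,5,5-tetrabromo-2-[(1R)-1-hydroxybutyl]-4-(triethylsilyloxy)pent-2-enoate (two epimers at C4; ester cis to the silyloxy carbon) | CCC[C@@H](O)/C(C(=O)OC)=C(\Br)C(O[Si](CC)(CC)CC)C(Br)(Br)Br | intermediate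
12 | methyl (2E)-3,5,5,5-tetrabromo-4-hydroxy-2-[(1R)-1-hydroxybutyl]pent-2-enoate (two epimers at C4) | CCC[C@@H](O)/C(C(=O)OC)=C(\Br)C(O)C(Br)(Br)Br | intermediate
13 | 4-bromo-3-[(1R)-1-hydroxybutyl]-5-(tribromomethyl)furan-2(5H)-one (two epimers at C5) | CCC[C@@H](O)C1=C(Br)C(C(Br)(Br)Br)OC1=O | intermediate
14 | 4-bromo-5-(dibromomethylidene)-3-[(1R)-1-hydroxybutyl]furan-2(5H)-one | CCC[C@@H](O)C1=C(Br)C(=C(Br)Br)OC1=O | intermediate
15 | (1R)-1-[4-bromo-5-(dibromomethylidene)-2-oxo-2,5-dihydrofuran-3-yl]butyl acetate | CCC[C@@H](OC(C)=O)C1=C(Br)C(=C(Br)Br)OC1=O | target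

**Total step count:** 6. **Longest linear sequence:** 6 steps (1 → 15).

**Steps most likely to fail**

Step 3. Bromide transfer from the bromosilane to the hindered internal ynoate may be slow, so that the allenolate is protonated before it meets the aldehyde, or an achiral silyl-cation pathway may erode the face selection. The fallback sets out from 6 and separates bond formation from stereocontrol. A stoichiometric metal-bromide halo-aldol with butanal (MgBr2·OEt2, or TiBr4 at −78 °C, CH2Cl2) should give methyl (2E)-3,5,5,5-tetrabromo-2-(1-hydroxybutyl)-4-(triethylsilyloxy)pent-2-enoate F1 as a mixture at C1'. Dess–Martin oxidation should then give methyl (2E)-3,5,5,5-tetrabromo-2-butanoyl-4-(triethylsilyloxy)pent-2-enoate F2. Corey–Bakshi–Shibata reduction with the (S)-methyl oxazaborolidine and catecholborane at −78 °C, the alkenyl group acting as the large substituent, should deliver the (R)-carbinol and come back to the route at 11.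

Step 1. Bromine may be transferred from the tribromomethyl group to the lithium acetylide (halophilic attack), or the lithium alkoxide may break down before the quench. The fallback sets out from 1 and avoids any stoichiometric metal acetylide in the presence of bromal. C-silylation through 3 (LiHMDS, THF, −78 °C, then TMSCl) should give methyl 3-(trimethylsilyl)prop-2-ynoate F3. Fluoride-catalysed alkynylsilane addition to 2 (TBAT 5 mol %, THF, −20 °C) should give, by silyl transfer to the alkoxide, methyl 5,5,5-tribromo-4-(trimethylsilyloxy)pent-2-ynoate F4. Brief treatment with 1 M HCl in THF at 0 °C removes the trimethylsilyl group and comes back to the route at 5.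

Step 4. Ring closure may stall because the electron-poor, crowded tribromomethyl carbinol is a weak nucleophile toward a methyl ester. The fallback sets out from 11 and closes the ring from an activated acid instead. Me3SnOH in 1,2-dichloroethane at 70 °C should cleave the methyl ester to (2E)-3,5,5,5-tetrabromo-2-[(1R)-1-hydroxybutyl]-4-(triethylsilyloxy)pent-2-enoic acid F5. Aqueous HF in MeCN should then give (2E)-3,5,5,5-tetrabromo-4-hydroxy-2-[(1R)-1-hydroxybutyl]pent-2-enoic acid F6. Carbodiimide activation (EDC·HCl, CH2Cl2, high dilution, 0 °C) should close the five-membered lactone in preference to the strained four-membered one and come back to the route at 13.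

**Further compounds**
F1 | step 3 | methyl (2E)-3,5,5,5-tetrabromo-2-(1-hydroxybutyl)-4-(triethylsilyloxy)pent-2-enoate (racemic at C1') | CCCC(O)/C(C(=O)OC)=C(\Br)C(O[Si](CC)(CC)CC)C(Br)(Br)Br
F2 | step 3 | methyl (2E)-3,5,5,5-tetrabromo-2-butanoyl-4-(triethylsilyloxy)pent-2-enoate | CCCC(=O)/C(C(=O)OC)=C(\Br)C(O[Si](CC)(CC)CC)C(Br)(Br)Br
F3 | step 1 | methyl 3-(trimethylsilyl)prop-2-ynoate | C[Si](C)(C)C#CC(=O)OC
F4 | step 1 | methyl 5,5,5-tribromo-4-(trimethylsilyloxy)pent-2-ynoate (racemic) | COC(=O)C#CC(O[Si](C)(C)C)C(Br)(Br)Br
F5 | step 4 | (2E)-3,5,5,5-tetrabromo-2-[(1R)-1-hydroxybutyl]-4-(triethylsilyloxy)pent-2-enoic acid | CCC[C@@H](O)/C(C(=O)O)=C(\Br)C(O[Si](CC)(CC)CC)C(Br)(Br)Br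
F6 | step 4 | (2E)-3,5,5,5-tetrabromo-4-hydroxy-2-[(1R)-1-hydroxybutyl]pent-2-enoic acid | CCC[C@@H](O)/C(C(=O)O)=C(\Br)C(O)C(Br)(Br)Br
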